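**Assumption:** (+)-O-methylpodocarpic acid, the phenol methyl ether of the resin acid (+)-podocarpic acid, is taken as a catalogue compound. If only podocarpic acid is available, add one step (Me2SO4, aq. NaOH).

## Retrosynthetic overview
1. Rings A/B and C4, C5 and C10 (including the axial 19-CO2H) are bought in (+)-O-methylpodocarpic acid (1). No ring is formed; aromatic ring C is dismantled.
2. Ring C is opened at C12–C13 by Birch reduction (2) and enol-ether-selective ozonolysis (3). C11–C12 stays on C9 as CH2CO2Me, and C14–C13 stays on C8 as CH2CHO, across a C8=C9 alkene.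
3. C13 leaves as CO in a light-driven deformylative allyl transposition (4). Old C14 becomes the exocyclic methylene C17, and C9–H is set from the α face.
4. The ester is reduced to alcohol 5. The C12–C13 bond is then made by Ni/photoredox deoxygenative coupling with the E-vinyl iodide built from but-2-yn-1-ol (6 → 7 → 8). This brings in C13–C16, the E-alkene and the acetate, giving target 9.

## Route

**Step 1**
Reactants: 1, (+)-O-methylpodocarpic acid (12-methoxypodocarpa-8,11,13-trien-19-oic acid; 4β-axial CO2H, 5α-H, 10β-CH3)
Product: 2, 12-methoxypodocarpa-8,12-dien-19-oic acid (tetrasubstituted C8=C9, enol ether C12=C13, CH2 at C11 and C14)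
Conditions: Li (8 equiv), NH3(l)–THF–t-BuOH, −78 → −33 °C; NH4Cl(s); cold pH 7 work-up; used crude
Reagents that add atoms: none
Why: Birch reduction gives the 1,4-diene that keeps the OMe-bearing and both alkyl-bearing carbons sp2; the lithium carboxylate is inert and no stereocenter is touched.

**Step 2**
Reactants: 2
Product: 3, 12,13-seco-podocarp-8-ene-12,19-dioic acid 12-methyl ester 13-al (trans-decalin with C8=C9; C9 bears CH2CO2Me, C8 bears CH2CHO; 19-CO2H free)
Conditions: O3 (1.0 equiv, Sudan Red end-point), CH2Cl2–MeOH 4:1, NaHCO3, cat. pyridine, −78 °C; then Me2S, −78 °C → rt; used promptly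
Reagents that add atoms: ozone, [O-][O+]=O
Why: In this Criegee ozonolysis the exposed enol ether reacts far faster than the buried ring-fusion tetrasubstituted alkene, and the ozonide splits to the C12 methyl ester plus a C13 carbonyl oxide that MeOH traps and Me2S reduces to the aldehyde; the buffer prevents enol-ether hydrolysis and conjugation.

**Step 3**
Reactants: 3
Product: 4, 12-methyl hydrogen 13,14,15,16-tetranorlabd-8(17)-ene-12,19-dioate (exocyclic C8=CH2, 9α-H, β-equatorial CH2CO2Me)
Conditions: (n-Bu4N)4W10O32 (2 mol %), Co(dmgH)2(py)Cl (5 mol %), MeCN (0.05 M), 390 nm LEDs, slow Ar sweep (removes CO), 25 °C; stop when the aldehyde is consumed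
Reagents that add atoms: none (CO is lost)
Why: Proposed new method: excited decatungstate abstracts the formyl H (the most hydridic and accessible C–H); the β,γ-unsaturated acyl radical loses CO rapidly to give the C14–C8–C9 allyl radical; Co(II) cobaloxime caps it at the primary C14 terminus; H delivery (SH2′ from reduced tungstate, or SE2′ protonation) then occurs at the γ-carbon C9 from the α face, because the β face is blocked by the axial C10 methyl, which releases C8=C17 and sets 9α-H. The product is a sink, since re-abstraction at C7–H or C9–H re-enters the same allyl-cobalt manifold. Closest known reaction types: decatungstate/cobaloxime dehydroformylation of aldehydes, contra-thermodynamic alkene isomerisation through allyl-cobaloximes, and direct-irradiation photodecarbonylation of β,γ-unsaturated aldehydes with formyl-H transfer to the γ-carbon.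

**Step 4**
Reactants: 4
Product: 5, 12-hydroxy-13,14,15,16-tetranorlabd-8(17)-en-19-oic acid
Conditions: LiOt-Bu (1.0 equiv), THF, 0 °C; then LiBH4 (2.5 equiv), MeOH (2.5 equiv), 0 °C → rt; aq. citric acid
Reagents that add atoms: none
Why: In this chemoselective borohydride ester reduction the unhindered primary ester is reduced while the hindered axial lithium carboxylate and the alkene are inert; pre-forming the carboxylate avoids acyloxyborohydride or borane species that could hydroborate C8=C17.

**Step 5**
Reactants: 6, but-2-yn-1-ol
Product: 7, (E)-3-iodobut-2-en-1-ol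
Conditions: DIBAL-H (1.0 equiv), THF, 0 °C; Cp2ZrCl2/DIBAL-H (in situ Cp2Zr(H)Cl, 1.3 equiv), 0 °C → rt; I2, −78 °C
Reagents that add atoms: iodine, II
Why: Syn-hydrozirconation places Zr on the methyl-bearing carbon (the smaller substituent), and iodinolysis with retention puts I trans to CH2OH, giving the E isomer.

**Step 6**
Reactants: 7
Product: 8, (E)-3-iodobut-2-en-1-yl acetate
Conditions: Ac2O, pyridine, cat. DMAP, CH2Cl2, 0 °C → rt
Reagents that add atoms: acetic anhydride, CC(=O)OC(C)=O
Why: This is a standard O-acetylation and the alkene geometry is untouched.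

**Step 7**
Reactants: 5 and 8
Product: 9, 15-acetoxyisocupressic acid, (13E)-15-acetoxylabda-8(17),13-dien-19-oic acid (target)
Conditions: 5, 5,7-di-tert-butyl-3-phenylbenzoxazolium BF4 (1.6 equiv), pyridine (2.6 equiv), MTBE, rt, 15 min, filter; then 8 (1.5 equiv), NiBr2·dtbbpy (5 mol %), [Ir(ppy)2(dtbbpy)]PF6 (1.5 mol %), quinuclidine (2.75 equiv), DMA–MTBE, 450 nm LEDs, rt; aq. citric acid
Reagents that add atoms: none beyond reactant 8, I/C(C)=C/COC(C)=O
Why: Proposed new method: the alcohol condenses with the benzoxazolium salt to a 2-alkoxybenzoxazoline; SET oxidation by excited Ir, deprotonation and β-scission then release the primary C12 radical, a 4-pentenyl type whose 4-exo and 5-endo closures are too slow to compete. Ni(0) inserts into the C–I bond of 8 with retention, captures the radical, and Ni(III) reductively eliminates the C12–C13 bond, so the E geometry comes directly from 8. The photocatalyst is too weak to oxidise the carboxylate or quinuclidine, and its triplet energy is too low to isomerise isolated alkenes. Closest known reaction types: the same NHC-alcohol deoxygenative Ni/photoredox coupling with aryl halides, and Ni/photoredox alkyl-radical couplings with alkenyl halides that retain geometry. The new elements are the alkenyl iodide partner and the free hindered carboxylate.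

## Compound list
1 | (+)-O-methylpodocarpic acid | COc1ccc2c(c1)[C@@]1(C)CCC[C@](C)(C(=O)O)[C@@H]1CC2 | starting material
2 | 12-methoxypodocarpa-8,12-dien-19-oic acid | COC1=CCC2=C(C1)[C@@]1(C)CCC[C@](C)(C(=O)O)[C@@H]1CC2 | intermediate
3 | 12,13-seco-podocarp-8-ene 12-methyl ester 13-al 19-acid | COC(=O)CC1=C(CC=O)CC[C@@H]2[C@]1(C)CCC[C@]2(C)C(=O)O | intermediate
4 | 12-methyl hydrogen 13,14,15,16-tetranorlabd-8(17)-ene-12,19-dioate | C=C1CC[C@@H]2[C@](C)(CCC[C@]2(C)C(=O)O)[C@H]1CC(=O)OC | intermediate
5 | 12-hydroxy-13,14,15,16-tetranorlabd-8(17)-en-19-oic acid | C=C1CC[C@@H]2[C@](C)(CCC[C@]2(C)C(=O)O)[C@H]1CCO | intermediate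
6 | but-2-yn-1-ol | CC#CCO | starting material
7 | (E)-3-iodobut-2-en-1-ol | I/C(C)=C/CO | intermediate
8 | (E)-3-iodobut-2-en-1-yl acetate | I/C(C)=C/COC(C)=O | intermediate
9 | 15-acetoxyisocupressic acid | C=C1CC[C@@H]2[C@](C)(CCC[C@]2(C)C(=O)O)[C@H]1CC/C(C)=C/COC(C)=O | target

**Stereochemistry ledger:** C4, C5 and C10 are bought in 1 and never touched. C9 is set in Step 3 under control of C10/C5. The 13E alkene is fixed in Step 5 and carried through Step 7 with retention.

## Step count
Total steps: 7. Longest linear sequence: 5 (Steps 1, 2, 3, 4, 7).

## Steps most likely to fail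
1. **Step 3 (new method).**
   - Risks: back-HAT at C14 gives the 8-methyl-Δ8 isomer; Co–H elimination gives dienes; over-irradiation dehydrogenates ring A.
   - Fallback (known chemistry, different logic): shorten CH2CHO of 3 to the conjugated C14 enal (silyl enol ether, then O3). Form the tosylhydrazone, reduce it with catecholborane and warm with NaOAc. The allylic-diazene retro-ene transposes the alkene to C8=C17 and delivers 9α-H.
2. **Step 7 (new partner class).**
   - Risks: the carboxylate disturbs the alkoxy-benzoxazoline adduct; Ni(0) ionises the allylic acetate; 1,5-HAT occurs from allylic C7–H.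
   - Fallback (known chemistry): Appel iodination of 5, then zinc insertion on the sodium carboxylate. Carry out a Pd-catalysed Negishi coupling with the TBS ether of 7 (retention of geometry), then TBAF and Ac2O/pyridine.
3. **Step 2.**
   - Risks: ozone also attacks C8=C9; aldehyde 3 slips into conjugation or undergoes aldol reaction.
   - Fallback: dihydroxylate only the enol ether (cat. OsO4, NMO) to the 13-hydroxy-12-ketone. Cleave it with Pb(OAc)4 in MeOH, which gives the same methyl ester/aldehyde 3 without ozone.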